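**Retrosynthetic overview**
- Target ⇐ Markovnikov hydration (cobalt hydride/O2) of a C8 exocyclic methylene ⇐ methylenation of the C8 ketone; the acetate is carried from the start.
- C8 ketone ⇐ one-pot cuprate methylation at C10 (creates the cis ring fusion) and C9 alkylation of a (4aS)-enone with the C11–C15 iodide, which comes from (S)-citronellol (C13) by alkene cleavage and iododecarboxylation.
- Key step: (4aS)-enone ⇐ Birch dearomatization of 6-methoxy-1,1-dimethyltetralin run straight into an amine-catalysed enantioselective β,γ→α,β isomerization; this sets C5, which then relays to C10, C9 and C8.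
- Rings: ring A is the saturated ring of 6-methoxy-1-tetralone (C4 gem-dimethyl by Reetz methylation); ring B is its anisole ring, dearomatized; no ring is closed.

Positions are given in labdane numbering (C4 gem-dimethyl, C5 ring-fusion CH, C8 carbinol, C9 side-chain carbon, C10 angular-methyl carbon, C13 side-chain methine). The SMILES encodes (5S,8R,9R,10R,13S): H-5, H-9, the C10 methyl and the C8 hydroxyl are on one face, so the decalin is cis-fused (the C10 epimer of the sclareol-type skeleton), with the side chain trans to the angular methyl and to the hydroxyl.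

The pseudoenantiomer of the primary amine that gives the (4aS)-enone in step 2 is chosen by trial.

**Step 1**
Reactants: 1 6-methoxy-1-tetralone (6-methoxy-3,4-dihydronaphthalen-1(2H)-one)
Product: 2 6-methoxy-1,1-dimethyl-1,2,3,4-tetrahydronaphthalene
Conditions: Me2Zn (2.2 equiv), TiCl4 (2.2 equiv), CH2Cl2, −40 °C to rt
Reagents that add atoms: dimethylzinc, C[Zn]C
Why: Reetz geminal dimethylation, in which Me2TiCl2 formed in the flask methylates the aryl ketone and the p-methoxybenzylic titanium alkoxide ionises and takes a second methyl, giving the C4 gem-dimethyl group without any stereocentre.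

**Step 2**
Reactants: 2 6-methoxy-1,1-dimethyl-1,2,3,4-tetrahydronaphthalene
Product: 5 (4aS)-5,5-dimethyl-4,4a,5,6,7,8-hexahydronaphthalen-2(3H)-one, via dienol ether 3 (not isolated), via β,γ-enone 4 (not isolated)
Conditions: Li, NH3(l), THF, t-BuOH, −78 to −33 °C, NH4Cl quench; (CO2H)2, MeOH–H2O, 0 °C; crude 4, 9-amino-9-deoxy-epi-quinidine or 9-amino-9-deoxy-epi-quinine (10 mol %, the one that gives the drawn configuration), CF3CO2H (20 mol %), PhMe, −25 °C
Reagents that add atoms: water, O
Why: Birch reduction breaks the anisole ring into the 2,5-dihydro enol ether that keeps the tetrasubstituted C5=C10 alkene, mild acid hydrolysis gives the achiral β,γ-enone, and the chiral primary amine then effects an enantioselective olefin isomerization (iminium, dienamine through the quinuclidine base, face-selective γ-protonation at C5 by the quinuclidinium) that is driven by conjugation and sets C5 as S.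

**Step 3**
Reactants: 6 (S)-citronellol, (3S)-3,7-dimethyloct-6-en-1-ol
Product: 7 (S)-citronellyl acetate, (3S)-3,7-dimethyloct-6-en-1-yl acetate
Conditions: Ac2O, pyridine, DMAP (cat.), CH2Cl2, 0 °C to rt
Reagents that add atoms: acetic anhydride, CC(=O)OC(C)=O
Why: DMAP-catalysed acylation of the primary alcohol installs the final acetate at the outset and leaves the remote stereocentre (future C13) untouched.

**Step 4**
Reactants: 7 (S)-citronellyl acetate
Product: 8 (4S)-6-acetoxy-4-methylhexanoic acid
Conditions: RuCl3 hydrate (2 mol %), NaIO4 (4 equiv), EtOAc–MeCN–H2O, rt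
Reagents that add atoms: sodium periodate, [Na+].[O-]I(=O)(=O)=O; water, O
Why: Catalytic RuO4 oxidative cleavage of the trisubstituted alkene gives the carboxylic acid and acetone, and the methyl-bearing stereocentre is not adjacent to any reacting carbon.

**Step 5**
Reactants: 8 (4S)-6-acetoxy-4-methylhexanoic acid
Product: 9 (3R)-5-iodo-3-methylpentyl acetate
Conditions: PhI(OAc)2 (0.6 equiv), I2 (0.6 equiv), hν (tungsten lamp), cyclohexane, reflux
Reagents that add atoms: iodine, II
Why: Suárez iododecarboxylation (radical Hunsdiecker-type reaction through the acyl hypoiodite) shortens the chain by one carbon to the primary iodide; the stereocentre is untouched and its descriptor changes to R only because the priorities change.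

**Step 6**
Reactants: 5 (4aS)-5,5-dimethyl-4,4a,5,6,7,8-hexahydronaphthalen-2(3H)-one; 9 (3R)-5-iodo-3-methylpentyl acetate
Product: 12 (3S)-3-methyl-5-[(1R,4aS,8aR)-5,5,8a-trimethyl-2-oxodecahydronaphthalen-1-yl]pentyl acetate, via lithium enolate 10 (not isolated), via C9-epimeric ketone 11 (not isolated)
Conditions: MeLi (2.2 equiv), CuI (1.1 equiv), Et2O, 0 °C, then 5, −20 to 0 °C; 9 (1.3 equiv), THF–HMPA, −20 °C to rt; aq. NH4Cl; crude, DBU (0.3 equiv), PhMe, 40 °C
Reagents that add atoms: methyllithium (delivered as Me2CuLi), [Li]C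
Why: Gilman conjugate addition followed by enolate alkylation: the methyl enters C10 axially on the face of H-5 (anti to the pseudoaxial C4–C5 bond, the trans pathway being blocked by the axial C4 methyl), as in the classical cis-selective angular methylation of Δ1(9)-octal-2-ones; the regiodefined enolate is alkylated at C9 by the primary iodide, and DBU equilibrates the enolisable C9 centre to the equatorial side chain trans to the angular methyl (expected about 5:1, minor epimer recycled).

**Step 7**
Reactants: 12 (3S)-3-methyl-5-[(1R,4aS,8aR)-5,5,8a-trimethyl-2-oxodecahydronaphthalen-1-yl]pentyl acetate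
Product: 13 (3S)-3-methyl-5-[(1S,4aS,8aR)-5,5,8a-trimethyl-2-methylidenedecahydronaphthalen-1-yl]pentyl acetate
Conditions: Zn, CH2Br2, TiCl4, THF–CH2Cl2, 0 °C to rt
Reagents that add atoms: dibromomethane, BrCBr
Why: Takai–Lombardo methylenation with the non-basic Zn/CH2Br2/TiCl4 reagent converts the hindered ketone into the exocyclic alkene without epimerising C9 or touching the acetate; the C9 descriptor changes to S by priority only.

**Step 8**
Reactants: 13 (3S)-3-methyl-5-[(1S,4aS,8aR)-5,5,8a-trimethyl-2-methylidenedecahydronaphthalen-1-yl]pentyl acetate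
Product: 14 (3S)-5-[(1R,2R,4aS,8aR)-2-hydroxy-2,5,5,8a-tetramethyldecahydronaphthalen-1-yl]-3-methylpentyl acetate (target)
Conditions: Co(acac)2 (20 mol %), PhSiH3 (2.5 equiv), O2 (1 atm), THF, rt
Reagents that add atoms: dioxygen, O=O
Why: Mukaiyama hydration (cobalt hydride hydrogen-atom transfer, O2 capture, reduction) puts H on the CH2 terminus and gives the tertiary C8 radical, which is trapped by O2 on the face opposite the axial C1 methylene of the cis-decalin, giving the equatorial 8-hydroxyl trans to the side chain and cis to the angular methyl.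

**Compound list**
1 | 6-methoxy-1-tetralone (6-methoxy-3,4-dihydronaphthalen-1(2H)-one) | COc1ccc2C(=O)CCCc2c1 | starting material
2 | 6-methoxy-1,1-dimethyl-1,2,3,4-tetrahydronaphthalene | COc1ccc2c(c1)CCCC2(C)C | intermediate
3 | 6-methoxy-1,1-dimethyl-1,2,3,4,5,8-hexahydronaphthalene (achiral dienol ether, not isolated) | COC1=CCC2=C(C1)CCCC2(C)C | intermediate
4 | 5,5-dimethyl-3,4,5,6,7,8-hexahydronaphthalen-2(1H)-one (achiral β,γ-enone, not isolated) | O=C1CCC2=C(C1)CCCC2(C)C | intermediate
5 | (4aS)-5,5-dimethyl-4,4a,5,6,7,8-hexahydronaphthalen-2(3H)-one | O=C1C=C2CCCC(C)(C)[C@@H]2CC1 | intermediate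
6 | (S)-citronellol, (3S)-3,7-dimethyloct-6-en-1-ol | OCC[C@@H](C)CCC=C(C)C | starting material
7 | (S)-citronellyl acetate, (3S)-3,7-dimethyloct-6-en-1-yl acetate | CC(=O)OCC[C@@H](C)CCC=C(C)C | intermediate
8 | (4S)-6-acetoxy-4-methylhexanoic acid | CC(=O)OCC[C@@H](C)CCC(=O)O | intermediate
9 | (3R)-5-iodo-3-methylpentyl acetate | CC(=O)OCC[C@@H](C)CCI | intermediate
10 | lithium (4aS,8aR)-5,5,8a-trimethyl-3,4,4a,5,6,7,8,8a-octahydronaphthalen-2-olate (cis-fused enolate, not isolated) | [Li]OC1=C[C@]2(C)CCCC(C)(C)[C@@H]2CC1 | intermediate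
11 | (3S)-3-methyl-5-[(1S,4aS,8aR)-5,5,8a-trimethyl-2-oxodecahydronaphthalen-1-yl]pentyl acetate (C9 epimer of 12, not isolated) | CC(=O)OCC[C@@H](C)CC[C@H]1[C@]2(C)CCCC(C)(C)[C@@H]2CCC1=O | intermediate
12 | (3S)-3-methyl-5-[(1R,4aS,8aR)-5,5,8a-trimethyl-2-oxodecahydronaphthalen-1-yl]pentyl acetate | CC(=O)OCC[C@@H](C)CC[C@@H]1[C@]2(C)CCCC(C)(C)[C@@H]2CCC1=O | intermediate
13 | (3S)-3-methyl-5-[(1S,4aS,8aR)-5,5,8a-trimethyl-2-methylidenedecahydronaphthalen-1-yl]pentyl acetate | CC(=O)OCC[C@@H](C)CC[C@@H]1[C@]2(C)CCCC(C)(C)[C@@H]2CCC1=C | intermediate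
14 | (3S)-5-[(1R,2R,4aS,8aR)-2-hydroxy-2,5,5,8a-tetramethyldecahydronaphthalen-1-yl]-3-methylpentyl acetate | CC(=O)OCC[C@@H](C)CC[C@@H]1[C@]2(C)CCCC(C)(C)[C@@H]2CC[C@@]1(C)O | target

**Step count**
Total: 8 steps. Longest linear sequence: 6 steps (6 → 7 → 8 → 9 → 12 → 13 → 14); the sequence from the aromatic starting material 1 is 5 steps.

**Three steps most likely to fail**

Step 2. The γ-protonation at C5 takes place next to the quaternary C4, so the isomerization may be slow or give modest enantiomeric excess. The fallback sets out from 2 and returns at 5. Birch reduction of 2 followed by hydrolysis with aqueous HCl gives racemic 5,5-dimethyl-4,4a,5,6,7,8-hexahydronaphthalen-2(3H)-one F1. Addition of lithiated (S)-N,S-dimethyl-S-phenylsulfoximine (n-BuLi, THF, −78 °C) to its carbonyl gives two diastereomeric carbinols, the (4aS)-β-hydroxysulfoximine F2 and the (4aR)-β-hydroxysulfoximine F3, which are separated on silica. Heating F2 in toluene at 110 °C reverses the addition and releases 5 (Johnson resolution in place of asymmetric catalysis).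

Step 6. Alkylation at an enolate carbon next to a quaternary centre with an unactivated iodide is slow, so proton transfer and polyalkylation compete, and C9 is set only by a thermodynamic preference of about 1 kcal/mol. The fallback sets out from 9 and 5 and returns at 12. Kornblum oxidation of 9 (DMSO, NaHCO3, 100 °C) gives (3R)-3-methyl-5-oxopentyl acetate F4. Enolate 10, made from 5 and Me2CuLi as before, is trapped at −78 °C by F4 to give the aldol adduct (3R)-5-hydroxy-3-methyl-5-[(4aS,8aR)-5,5,8a-trimethyl-2-oxodecahydronaphthalen-1-yl]pentyl acetate F5. MsCl/Et3N then DBU eliminates this to the exocyclic enone (3S)-3-methyl-5-[(4aS,8aR)-5,5,8a-trimethyl-2-oxooctahydronaphthalen-1(2H)-ylidene]pentyl acetate F6. Hydrogenation (H2, Pd/C, EtOAc) delivers hydrogen to C9 from the face opposite the axial C1 methylene and gives 12, so C9 is set kinetically and a carbonyl addition replaces the SN2 step.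

Step 8. Capture of the C8 radical by O2 has an early transition state and may be only moderately face-selective, so the 8-epimer can form. The fallback sets out from 13 and returns at 14. mCPBA (CH2Cl2, NaHCO3, 0 °C) attacks the alkene from the face opposite the axial C1 methylene and gives the spiro-epoxide (3S)-3-methyl-5-[(1R,2R,4aS,8aR)-5,5,8a-trimethyloctahydro-1H-spiro[naphthalene-2,2'-oxiran]-1-yl]pentyl acetate F7. LiAlH4 (THF, 0 °C) opens it at the CH2 carbon and also cleaves the acetate, giving the diol (1R,2R,4aS,8aR)-1-[(3S)-5-hydroxy-3-methylpentyl]-2,5,5,8a-tetramethyldecahydronaphthalen-2-ol F8. Ac2O/pyridine at 0 °C acetylates only the primary hydroxyl and gives 14.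

**Further compounds**
F1 | step 2 | racemic 5,5-dimethyl-4,4a,5,6,7,8-hexahydronaphthalen-2(3H)-one | O=C1C=C2CCCC(C)(C)C2CC1
F2 | step 2 | (4aS)-5,5-dimethyl-2-{[(S)-N-methyl-S-phenylsulfonimidoyl]methyl}-2,3,4,4a,5,6,7,8-octahydronaphthalen-2-ol (carbinol centre as formed) | CN=[S@](=O)(CC1(O)C=C2CCCC(C)(C)[C@@H]2CC1)c1ccccc1
F3 | step 2 | (4aR)-5,5-dimethyl-2-{[(S)-N-methyl-S-phenylsulfonimidoyl]methyl}-2,3,4,4a,5,6,7,8-octahydronaphthalen-2-ol (carbinol centre as formed) | CN=[S@](=O)(CC1(O)C=C2CCCC(C)(C)[C@H]2CC1)c1ccccc1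
F4 | step 6 | (3R)-3-methyl-5-oxopentyl acetate | CC(=O)OCC[C@@H](C)CC=O
F5 | step 6 | (3R)-5-hydroxy-3-methyl-5-[(4aS,8aR)-5,5,8a-trimethyl-2-oxodecahydronaphthalen-1-yl]pentyl acetate (mixture at the two new centres) | CC(=O)OCC[C@@H](C)CC(O)C1[C@]2(C)CCCC(C)(C)[C@@H]2CCC1=O
F6 | step 6 | (3S)-3-methyl-5-[(4aS,8aR)-5,5,8a-trimethyl-2-oxooctahydronaphthalen-1(2H)-ylidene]pentyl acetate (E/Z mixture) | CC(=O)OCC[C@@H](C)CC=C1[C@]2(C)CCCC(C)(C)[C@@H]2CCC1=O
F7 | step 8 | (3S)-3-methyl-5-[(1R,2R,4aS,8aR)-5,5,8a-trimethyloctahydro-1H-spiro[naphthalene-2,2'-oxiran]-1-yl]pentyl acetate | CC(=O)OCC[C@@H](C)CC[C@@H]1[C@]2(C)CCCC(C)(C)[C@@H]2CC[C@@]1(C3)O3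
F8 | step 8 | (1R,2R,4aS,8aR)-1-[(3S)-5-hydroxy-3-methylpentyl]-2,5,5,8a-tetramethyldecahydronaphthalen-2-ol | OCC[C@@H](C)CC[C@@H]1[C@]2(C)CCCC(C)(C)[C@@H]2CC[C@@]1(C)O
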